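Readings and results are simulated from invented constants, noise included.

The chemist at this flask wants the most J from D and E, with a little Q present, and has two earlier runs to go on.

all flasks: D 0.050 M
- autumn: E 1 equiv; Q 3.5 mM; run made earlier
- dawn: E 1 equiv; Q 5.5 mM; run made earlier
- flask: E 1.00 equiv; Q 2.50 mM; time 25 min

| run | time / min | J / % | Z / % | D / % |
|---|---|---|---|---|
| autumn | 1.33 | 12.4 | 33.9 | 45.9 |
| autumn | 2.50 | 20.7 | 37.6 | 35.3 |
| autumn | 4.00 | 23.4 | 41.6 | 28.8 |
| autumn | 6.00 | 25.2 | 42.1 | 25.4 |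
| autumn | 10.0 | 23.1 | 49.4 | 20.3 |
| autumn | 15.0 | 21.7 | 54.2 | 18.1 |
| autumn | 25.0 | 18.3 | 62.0 | 13.0 |
| dawn | 1.33 | 12.9 | 32.5 | 43.8 |
| dawn | 2.50 | 20.4 | 37.8 | 33.0 |
| dawn | 4.00 | 24.2 | 38.4 | 25.6 |
| dawn | 6.00 | 25.8 | 40.8 | 22.6 |
| dawn | 10.0 | 24.6 | 46.6 | 18.4 |
| dawn | 15.0 | 21.8 | 50.6 | 14.8 |
| dawn | 25.0 | 18.4 | 58.6 | 11.3 |

(scatter of a reading: 0.5 percentage points)

- the best time, 25 min at the latest, for J
- the amount of J, in percent of the D charged, at that time

In both runs the three complexes fall short of the D charged. At 25.0 min the autumn run lacks 6.70% against a Q charge of 7.00% of D, and the dawn run lacks 11.7% against 11.0%. The autumn gap already stands at 7.80% by 1.33 min. My own reckoning is therefore that Q removes its own amount of D before the first reading. For this flask, Q charged over D charged gives 5.00%, the tied share: the part of D lost to Q, leaving D, Z and J a pool of 95.0%. The J readings barely follow that share, since both runs read highest at 6.00 min, with 25.2% in autumn and 25.8% at dawn, so I expect a top near that time and near those readings.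

The forecast gave 24.6% at 6 min, holding that “J barely responds to this”. The flask gives 24.6% at 5.75 min.

    Q + D → X (k = 3.70 L mol⁻¹ s⁻¹)
    D + E → G + Z (k = 0.270 L mol⁻¹ s⁻¹)
    L ⇌ G, rate k3*(cs3 - [G]) while solid is left; crystals form when [G] > cs3 (solubility = 1.90 mM, k = 0.190 s⁻¹)
    Z + E ⇌ G + J (K = 0.320, k = 0.260 L mol⁻¹ s⁻¹)

In the flask, Q + D → X ran alongside D + E → G + Z, which at the start used D at 1.5 times the rate of the Q step; the half-life of Q by its step alone at the charges was 0.062 min, and by 2.50 min Q stood at 0% and X at 5.00%, which matches 5.00%. At 5.75 min, with E down to 6.89% of its charge, J stood at its top and D, Z and J together held 95.0%; by 25.0 min, J had fallen to 17.2% while Z rose to 62.9%. A neighbouring flask with 0.600 equiv of E, the limiting reagent there with 1.0% left, also showed X at 5.00% at 25.0 min, and its D, Z and J together held 95.0%, of which J was 4.57%.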